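**Retrosynthetic overview**

1. Target ⇐ (Z,Z)-cyclodecadiene-1,4-dione carrying only the C-8 hydroxyl; a relay Evans–Tishchenko sequence (cinnamaldehyde, then acetaldehyde) sets C-6 and C-3 and installs both esters.
2. Ten-membered ring ⇐ thermal cycloreversion of a tricyclo[4.4.0.0^2,5]decanedione ⇐ photochemical [2+2] of a cyclohexenone with a cyclobutenone ketal (the C4–C5 and C1–C10 bonds are made by light).
3. Cyclohexenone (5-hydroxypiperitone) ⇐ RCM of a β-hydroxy dienone ⇐ trans-α-isopropyl-β-hydroxybutyrolactone ⇐ (R)-3-hydroxy-γ-butyrolactone (the only bought stereocentre, C-8).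
4. Cyclobutene ⇐ chloro(methyl)ketene + phenyl vinyl sulfide, ketalisation, reductive elimination.
5. Ring order: cyclohexenone (RCM) and cyclobutene (ketene [2+2]) → 6-4-4 tricycle (hν) → cyclodecadiene (heat).

Assumption: the SMILES is taken literally, i.e. both ring double bonds have the ring carbons cis (Z,Z) and the centres are 3R,6S,7R,8S.
Locants used in the explanations (germacrane numbering): C1=C10(Me), C3–OH, C4(Me)=C5, C6–OAc, C7–iPr, C8–O-cinnamoyl.

**Route**

Step 1
Reactants: 1 (R)-3-hydroxy-γ-butyrolactone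
Product: 2 (3R,4R)-4-hydroxy-3-(propan-2-yl)oxolan-2-one
Conditions: LDA (2.2 equiv), THF, −78 °C; DMPU, i-PrI (3 equiv), −78 → −25 °C
Reagents that add atoms: 2-iodopropane (CC(C)I)
Why: Fráter–Seebach-type alkylation of the lactone dianion, in which the electrophile enters anti to the β-oxido group of the five-membered enolate, so the bought carbinol centre (future C-8) sets the isopropyl-bearing carbon (future C-7) trans.

Step 2
Reactants: 2 (3R,4R)-4-hydroxy-3-(propan-2-yl)oxolan-2-one
Product: 3 ethyl (2R,3R)-4-bromo-3-hydroxy-2-(propan-2-yl)butanoate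
Conditions: HBr (33% in AcOH), 50 °C; then EtOH, 50 °C
Reagents that add atoms: hydrogen bromide (Br); ethanol (CCO)
Why: Acid-mediated SN2 opening of the γ-lactone at its primary C–O bond by bromide followed by Fischer esterification, the standard hydroxybutyrolactone to 4-bromo-3-hydroxybutanoate conversion, which touches no stereocentre.

Step 3
Reactants: 3 ethyl (2R,3R)-4-bromo-3-hydroxy-2-(propan-2-yl)butanoate
Product: 5 ethyl (2R,3S)-3-hydroxy-5-methyl-2-(propan-2-yl)hex-5-enoate, via epoxy ester 4 (not isolated)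
Conditions: NaH (1.0 equiv), THF, −20 → 0 °C; then CH2=C(Me)MgBr (1.5 equiv), CuI (10 mol%), −40 °C
Reagents that add atoms: isopropenylmagnesium bromide (CC(=C)[Mg]Br)
Why: Intramolecular Williamson closure to the terminal epoxide and copper-catalysed Grignard opening at the unhindered CH2 (the hindered ester is inert at −40 °C), so the carbinol centre is retained (its descriptor changes only through CIP priorities).

Step 4
Reactants: 5 ethyl (2R,3S)-3-hydroxy-5-methyl-2-(propan-2-yl)hex-5-enoate
Product: 7 (4R,5S)-5-hydroxy-7-methyl-4-(propan-2-yl)octa-1,7-dien-3-one, via Weinreb amide 6 (not isolated)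
Conditions: MeNH(OMe)·HCl, i-PrMgCl, THF, −20 → 0 °C; then CH2=CHMgBr, 0 °C; inverse quench into cold aq. citric acid
Reagents that add atoms: N,O-dimethylhydroxylamine hydrochloride (CNOC.Cl) (in 6); vinylmagnesium bromide (C=C[Mg]Br)
Why: One-pot Weinreb ketone synthesis, in which the in situ N-methoxy-N-methylamide forms a stable magnesium chelate that takes up exactly one vinyl Grignard and keeps the α-centre from enolising until the acidic quench.

Step 5
Reactants: 7 (4R,5S)-5-hydroxy-7-methyl-4-(propan-2-yl)octa-1,7-dien-3-one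
Product: 8 (5S,6R)-5-hydroxy-3-methyl-6-(propan-2-yl)cyclohex-2-en-1-one
Conditions: Hoveyda–Grubbs II (5 mol%), CH2Cl2 (5 mM), 40 °C
Reagents that add atoms: none
Why: Ring-closing metathesis between the enone vinyl group and the 1,1-disubstituted alkene closes the 3-methylcyclohexenone with loss of ethene under neutral conditions that spare the β-hydroxy ketone (which would aromatise to thymol on dehydration).

Step 6
Reactants: 9 2-chloropropanoyl chloride (racemic); 10 phenyl vinyl sulfide
Product: 12 2-chloro-2-methyl-3-(phenylsulfanyl)cyclobutan-1-one (racemic diastereomer mixture), via chloro(methyl)ketene 11 (not isolated)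
Conditions: Et3N, Et2O, reflux, slow addition of 9
Reagents that add atoms: none
Why: Dehydrochlorination gives chloro(methyl)ketene, which undergoes thermal ketene–alkene [2+2] cycloaddition with the electron-rich vinyl sulfide, the carbonyl carbon bonding to the terminal CH2 so that sulfur ends up at C-3; the stereo mixture is irrelevant.

Step 7
Reactants: 12 2-chloro-2-methyl-3-(phenylsulfanyl)cyclobutan-1-one
Product: 13 2-chloro-1,1-dimethoxy-2-methyl-3-(phenylsulfanyl)cyclobutane
Conditions: HC(OMe)3, MeOH, p-TsOH (cat.), 0 °C → rt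
Reagents that add atoms: trimethyl orthoformate (COC(OC)OC)
Why: Acid-catalysed ketalisation with orthoformate as water scavenger, favoured by relief of angle strain at the cyclobutanone carbon and by the α-chloro activation.

Step 8
Reactants: 13 2-chloro-1,1-dimethoxy-2-methyl-3-(phenylsulfanyl)cyclobutane
Product: 14 4,4-dimethoxy-1-methylcyclobut-1-ene
Conditions: LiDBB (2.2 equiv), THF, −78 °C; aq. NaOH wash, distillation
Reagents that add atoms: none
Why: Reductive vicinal elimination (Boord-type olefin synthesis), in which reduction of either the C–Cl or the C–SPh bond gives a carbanion that expels the other, far better leaving group than ketal methoxide, fixing the double bond between C(Me) and CH.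

Step 9
Reactants: 8 (5S,6R)-5-hydroxy-3-methyl-6-(propan-2-yl)cyclohex-2-en-1-one; 14 4,4-dimethoxy-1-methylcyclobut-1-ene
Product: 16 (8R,9S)-9-hydroxy-1,5-dimethyl-8-(propan-2-yl)tricyclo[4.4.0.0^{2,5}]decane-4,7-dione (cis-anti-cis isomer shown; ring-fusion isomers accompany it), via photoadduct ketal 15 (not isolated)
Conditions: hν (350 nm, Pyrex), 14 (4 equiv), CH2Cl2, −30 °C; then p-TsOH (cat.), acetone/H2O, rt
Reagents that add atoms: water (O)
Why: Enone–alkene [2+2] photocycloaddition through the triplet 1,4-biradical forms the C1–C10 and C4–C5 bonds, the enone β-carbon bonding to the unsubstituted cyclobutene CH and the α-keto radical closing on the tertiary centre so that the head-to-head adducts avoid vicinal quaternary carbons (any head-to-tail isomer is removed by chromatography), after which ketal hydrolysis unmasks the C-3 ketone; the four new ring-fusion centres are transient, so facial and cis/trans mixtures converge in step 10, and C-7/C-8 are untouched.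

Step 10
Reactants: 16 (8R,9S)-9-hydroxy-1,5-dimethyl-8-(propan-2-yl)tricyclo[4.4.0.0^{2,5}]decane-4,7-dione
Product: 20 (2Z,6Z,9S,10R)-9-hydroxy-3,7-dimethyl-10-(propan-2-yl)cyclodeca-2,6-diene-1,4-dione, via TMS tricycle 17 (not isolated), via TMS E-enedione 18 (not isolated), via TMS Z-enedione 19 (not isolated)
Conditions: BSA (1.3 equiv), o-xylene (0.01 M, degassed, BHT), 60 °C then 165 °C (sealed tube); rt, I2 (5 mol%), visible light; then 1 M HCl, THF, 0 °C
Reagents that add atoms: N,O-bis(trimethylsilyl)acetamide (CC(=N[Si](C)(C)C)O[Si](C)(C)C) (silyl group in 17–19 only)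
Why: Thermal cycloreversion of the bicyclo[2.2.0]hexanone (photo-thermal olefin metathesis) through the α-keto-stabilised cyclohexane-1,4-diyl opens the ten-membered ring with C1=C10 formed Z from the chair diyl (C-9 axial), a Cope shift being impossible because it would create a ketene at C-3, while the transient TMS ether blocks retro-aldol cleavage and iodine-atom catalysis equilibrates the 4E enedione to the Z geometry preferred in a ten-membered ring.

Step 11
Reactants: 20 (2Z,6Z,9S,10R)-9-hydroxy-3,7-dimethyl-10-(propan-2-yl)cyclodeca-2,6-diene-1,4-dione; 21 (E)-cinnamaldehyde; 22 acetaldehyde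
Product: 24 (1S,3Z,6R,7Z,9S,10R)-9-(acetyloxy)-6-hydroxy-3,7-dimethyl-10-(propan-2-yl)cyclodeca-3,7-dien-1-yl (2E)-3-phenylprop-2-enoate (target), via hydroxy enone cinnamate 23 (not isolated)
Conditions: SmI2 (0.3 equiv) pre-aged with 21 (2 equiv), THF, −20 °C, then 20; after consumption of 20 add 22 (20 equiv), −20 °C → rt
Reagents that add atoms: none
Why: Proposed new method: a relay Evans–Tishchenko reduction in which the known Sm(III)-catalysed step comes first (the hemiacetal of C8–OH with cinnamaldehyde delivers hydride to C6=O through the six-membered chair transition state, giving the 6,8-anti alcohol (6S) and the C-8 cinnamate), followed by an unprecedented vinylogous 1,4-variant in which the new C6–O–Sm alkoxide forms a hemiacetal with acetaldehyde and, with Sm(III) chelating the C-3 carbonyl held close by the (Z)-C4=C5 bond, transfers hydride through a seven-membered transition state from the face of O-6 (a three-atom bridge across the ring must be cis), which sets 3R and leaves the acetate on O-6; the closest known reaction types are the Evans–Tishchenko 1,3-anti reduction of β-hydroxy ketones and Sm-catalysed intramolecular Tishchenko hydride shifts.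

**Compound list**

1 | (R)-3-hydroxy-γ-butyrolactone [(4R)-4-hydroxyoxolan-2-one] | O=C1OC[C@H](O)C1 | starting material
2 | (3R,4R)-4-hydroxy-3-(propan-2-yl)oxolan-2-one (trans) | O=C1OC[C@H](O)[C@H]1C(C)C | intermediate
3 | ethyl (2R,3R)-4-bromo-3-hydroxy-2-(propan-2-yl)butanoate | BrC[C@H](O)[C@@H](C(C)C)C(=O)OCC | intermediate
4 | ethyl (2R)-3-methyl-2-[(2R)-oxiran-2-yl]butanoate | C1[C@H](O1)[C@@H](C(C)C)C(=O)OCC | intermediate (not isolated)
5 | ethyl (2R,3S)-3-hydroxy-5-methyl-2-(propan-2-yl)hex-5-enoate | C=C(C)C[C@H](O)[C@@H](C(C)C)C(=O)OCC | intermediate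
6 | (2R,3S)-3-hydroxy-N-methoxy-N,5-dimethyl-2-(propan-2-yl)hex-5-enamide | C=C(C)C[C@H](O)[C@@H](C(C)C)C(=O)N(C)OC | intermediate (not isolated)
7 | (4R,5S)-5-hydroxy-7-methyl-4-(propan-2-yl)octa-1,7-dien-3-one | C=C(C)C[C@H](O)[C@@H](C(C)C)C(=O)C=C | intermediate
8 | (5S,6R)-5-hydroxy-3-methyl-6-(propan-2-yl)cyclohex-2-en-1-one (trans) | O=C1C=C(C)C[C@H](O)[C@H]1C(C)C | intermediate
9 | 2-chloropropanoyl chloride (racemic) | CC(Cl)C(=O)Cl | starting material
10 | phenyl vinyl sulfide | C=CSc1ccccc1 | starting material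
11 | chloro(methyl)ketene | CC(Cl)=C=O | intermediate (not isolated)
12 | 2-chloro-2-methyl-3-(phenylsulfanyl)cyclobutan-1-one (racemic, cis/trans mixture) | CC1(Cl)C(Sc2ccccc2)CC1=O | intermediate
13 | 2-chloro-1,1-dimethoxy-2-methyl-3-(phenylsulfanyl)cyclobutane (racemic, cis/trans mixture) | COC1(OC)CC(Sc2ccccc2)C1(C)Cl | intermediate
14 | 4,4-dimethoxy-1-methylcyclobut-1-ene | CC1=CCC1(OC)OC | intermediate
15 | (8R,9S)-9-hydroxy-4,4-dimethoxy-1,5-dimethyl-8-(propan-2-yl)tricyclo[4.4.0.0^{2,5}]decan-7-one (cis-anti-cis head-to-head adduct shown) | O=C1[C@H](C(C)C)[C@@H](O)C[C@]2(C)[C@H]1[C@@]3(C)C(OC)(OC)C[C@@H]23 | intermediate (not isolated)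
16 | (8R,9S)-9-hydroxy-1,5-dimethyl-8-(propan-2-yl)tricyclo[4.4.0.0^{2,5}]decane-4,7-dione (cis-anti-cis shown) | O=C1[C@H](C(C)C)[C@@H](O)C[C@]2(C)[C@H]1[C@@]3(C)C(=O)C[C@@H]23 | intermediate
17 | (8R,9S)-1,5-dimethyl-8-(propan-2-yl)-9-[(trimethylsilyl)oxy]tricyclo[4.4.0.0^{2,5}]decane-4,7-dione | O=C1[C@H](C(C)C)[C@@H](O[Si](C)(C)C)C[C@]2(C)[C@H]1[C@@]3(C)C(=O)C[C@@H]23 | intermediate (not isolated)
18 | (2E,6Z,9S,10R)-3,7-dimethyl-10-(propan-2-yl)-9-[(trimethylsilyl)oxy]cyclodeca-2,6-diene-1,4-dione | O=C1/C=C(\C)C(=O)C/C=C(/C)C[C@H](O[Si](C)(C)C)[C@H]1C(C)C | intermediate (not isolated)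
19 | (2Z,6Z,9S,10R)-3,7-dimethyl-10-(propan-2-yl)-9-[(trimethylsilyl)oxy]cyclodeca-2,6-diene-1,4-dione | O=C1/C=C(/C)C(=O)C/C=C(/C)C[C@H](O[Si](C)(C)C)[C@H]1C(C)C | intermediate (not isolated)
20 | (2Z,6Z,9S,10R)-9-hydroxy-3,7-dimethyl-10-(propan-2-yl)cyclodeca-2,6-diene-1,4-dione | O=C1/C=C(/C)C(=O)C/C=C(/C)C[C@H](O)[C@H]1C(C)C | intermediate
21 | (E)-cinnamaldehyde | O=C/C=C/c1ccccc1 | starting material
22 | acetaldehyde | CC=O | starting material
23 | (1S,3Z,7Z,9S,10S)-9-hydroxy-3,7-dimethyl-6-oxo-10-(propan-2-yl)cyclodeca-3,7-dien-1-yl (2E)-3-phenylprop-2-enoate | O[C@H]1/C=C(/C)C(=O)C/C=C(/C)C[C@H](OC(=O)/C=C/c2ccccc2)[C@H]1C(C)C | intermediate (not isolated)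
24 | (1S,3Z,6R,7Z,9S,10R)-9-(acetyloxy)-6-hydroxy-3,7-dimethyl-10-(propan-2-yl)cyclodeca-3,7-dien-1-yl (2E)-3-phenylprop-2-enoate | CC(=O)O[C@H]1/C=C(/C)[C@H](O)C/C=C(/C)C[C@H](OC(=O)/C=C/c2ccccc2)[C@H]1C(C)C | target

**Step count**

Total steps: 11. Longest linear sequence: 8 (steps 1, 2, 3, 4, 5, 9, 10, 11).

**Three steps most likely to fail**

Step 1 (secondary iodide on a lactone dianion; E2 of 2-iodopropane may leave low conversion). The fallback sets out from 1 and comes back at 2. The same dianion is added to acetone (LDA, THF, −78 °C), a reliable aldol that again enters trans, to give (3S,4R)-4-hydroxy-3-(2-hydroxypropan-2-yl)oxolan-2-one F1. p-TsOH in toluene at 80 °C dehydrates the tertiary alcohol to (4R)-4-hydroxy-3-(propan-2-ylidene)oxolan-2-one F2. Hydroxyl-directed hydrogenation with [Ir(cod)(PCy3)(py)]PF6 and H2 in CH2Cl2 adds hydrogen to the face that carries the OH, which places the isopropyl group trans and gives 2.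

Step 10 (a hot β-silyloxy ketone and enedione: retro-aldol or elimination, epimerisation at C-7, or an unfavourable E/Z outcome). The fallback sets out from 16 and comes back at 23. The first Tishchenko reduction is moved in front of the ring opening: SmI2 (cat.) and cinnamaldehyde convert 16 into 7-hydroxy-1,5-dimethyl-4-oxo-8-(propan-2-yl)tricyclo[4.4.0.0^{2,5}]dec-9-yl (2E)-3-phenylprop-2-enoate F3 (C-6 ketone reduced anti to O-8, O-8 acylated). F3 has neither a β-hydroxy ketone nor an enolisable C-7. Heating F3 at 165 °C in xylene without silylation gives (1S,3Z,7E,9S,10S)-9-hydroxy-3,7-dimethyl-6-oxo-10-(propan-2-yl)cyclodeca-3,7-dien-1-yl (2E)-3-phenylprop-2-enoate F4, the Cope shift again being blocked by the C-3 ketone. I2 and visible light isomerise F4 to 23, which is then taken through the acetaldehyde stage of step 11.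

Step 11 (the proposed vinylogous Tishchenko stage: the 1,4-hydride transfer may be slow, the substrate may rest as its transannular hemiketal, or the cinnamoyl group may migrate from O-8 to O-6). The fallback sets out from 20 and comes back at 24, using known chemistry only. The cinnamaldehyde stage is run alone and 23 is isolated. Ac2O, DMAP and pyridine give (1S,3Z,7Z,9S,10R)-9-(acetyloxy)-3,7-dimethyl-6-oxo-10-(propan-2-yl)cyclodeca-3,7-dien-1-yl (2E)-3-phenylprop-2-enoate F5. Luche reduction (NaBH4, CeCl3·7H2O, MeOH, −78 °C) reduces the C-3 ketone 1,2 under substrate control, hydride coming from the ring periphery, to give 24. The facial selectivity of this reduction is not assured; any 3-epimer is separated and returned to F5 with MnO2.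

**Further compounds**

F1 | step 1 | (3S,4R)-4-hydroxy-3-(2-hydroxypropan-2-yl)oxolan-2-one | O=C1OC[C@H](O)[C@H]1C(C)(C)O
F2 | step 1 | (4R)-4-hydroxy-3-(propan-2-ylidene)oxolan-2-one | O=C1OC[C@H](O)C1=C(C)C
F3 | step 10 | 7-hydroxy-1,5-dimethyl-4-oxo-8-(propan-2-yl)tricyclo[4.4.0.0^{2,5}]dec-9-yl (2E)-3-phenylprop-2-enoate (cis-anti-cis; 7,9-trans) | O[C@@H]1[C@H](C(C)C)[C@@H](OC(=O)/C=C/c4ccccc4)C[C@]2(C)[C@H]1[C@@]3(C)C(=O)C[C@@H]23
F4 | step 10 | (1S,3Z,7E,9S,10S)-9-hydroxy-3,7-dimethyl-6-oxo-10-(propan-2-yl)cyclodeca-3,7-dien-1-yl (2E)-3-phenylprop-2-enoate | O[C@H]1/C=C(\C)C(=O)C/C=C(/C)C[C@H](OC(=O)/C=C/c2ccccc2)[C@H]1C(C)C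
F5 | step 11 | (1S,3Z,7Z,9S,10R)-9-(acetyloxy)-3,7-dimethyl-6-oxo-10-(propan-2-yl)cyclodeca-3,7-dien-1-yl (2E)-3-phenylprop-2-enoate | CC(=O)O[C@H]1/C=C(/C)C(=O)C/C=C(/C)C[C@H](OC(=O)/C=C/c2ccccc2)[C@H]1C(C)C
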